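**Retrosynthetic overview**
- Gardenin A ⇐ 5,6,7,8,3',4',5'-heptamethoxyflavone by carbonyl-directed cleavage of the peri 5-OMe only.
- Flavone ring C ⇐ iodine/DMSO oxidative cyclisation of a 2'-hydroxychalcone (O1–C2 closure, then dehydrogenation).
- Chalcone ⇐ intermolecular Claisen–Schmidt aldol condensation of 2'-hydroxy-3',4',5',6'-tetramethoxyacetophenone with 3,4,5-trimethoxybenzaldehyde (key C–C bond).
- Acetophenone ⇐ C-acetylation of 2,3,4,5-tetramethoxyphenol ⇐ two formyl-to-hydroxyl (Baeyer–Villiger) cycles from 2,3,4-trimethoxybenzaldehyde.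
- Ring order: rings A and B are bought as benzenes; only the pyranone ring C is built, last.

Assumption: Gardenin A has no stereocentre and is achiral, so there is no enantiomer to select; the only stereo-elements on the way are the E-alkene of 13 and the transient racemic centres of 12, 14 and 15, all erased in step 7.

**Step 1**
Reactants: 1 2,3,4-trimethoxybenzaldehyde
Product: 3 2,3,4-trimethoxyphenol, via 2,3,4-trimethoxyphenyl formate 2 (not isolated)
Conditions: mCPBA, CH2Cl2, 0 °C → rt; aq. NaHCO3 wash; then HCl (cat.), MeOH, rt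
Reagents that add atoms: meta-chloroperoxybenzoic acid (mCPBA), OOC(=O)c1cccc(Cl)c1
Why: Baeyer–Villiger (Dakin-type) oxidation, in which the aryl group carrying ortho and para methoxy donors migrates in preference to hydride, and the labile aryl formate is then cleaved by acid-catalysed methanolysis.

**Step 2**
Reactants: 3 2,3,4-trimethoxyphenol
Product: 4 1,2,3,4-tetramethoxybenzene
Conditions: MeI, K2CO3, acetone, reflux
Reagents that add atoms: iodomethane, CI
Why: Williamson ether synthesis (SN2 O-methylation of the phenoxide), with no competing nucleophile present.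

**Step 3**
Reactants: 4 1,2,3,4-tetramethoxybenzene
Product: 6 2,3,4,5-tetramethoxybenzaldehyde, via aryl iminium chloride 5 (not isolated)
Conditions: POCl3, DMF, 0 → 80 °C; then H2O, 50 °C
Reagents that add atoms: N,N-dimethylformamide, CN(C)C=O; water, O
Why: Vilsmeier–Haack formylation of a strongly activated arene whose two free positions are equivalent, so only one aldehyde can form after hydrolysis of the iminium salt.

**Step 4**
Reactants: 6 2,3,4,5-tetramethoxybenzaldehyde
Product: 8 2,3,4,5-tetramethoxyphenol, via 2,3,4,5-tetramethoxyphenyl formate 7 (not isolated)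
Conditions: mCPBA, CH2Cl2, 0 °C → rt; aq. NaHCO3 wash; then HCl (cat.), MeOH, rt
Reagents that add atoms: meta-chloroperoxybenzoic acid (mCPBA), OOC(=O)c1cccc(Cl)c1
Why: second Baeyer–Villiger (Dakin-type) oxidation, again favoured by the ortho and para methoxy groups, followed by methanolysis of the formate.

**Step 5**
Reactants: 8 2,3,4,5-tetramethoxyphenol
Product: 10 1-(2-hydroxy-3,4,5,6-tetramethoxyphenyl)ethan-1-one, via difluoroboron chelate 9 (not isolated)
Conditions: AcOH, BF3·OEt2 (3 equiv), 90 °C; then H2O, EtOH, 60 °C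
Reagents that add atoms: acetic acid, CC(=O)O
Why: BF3-mediated Friedel–Crafts C-acylation (Fries-type) at the single free ring position ortho to the hydroxyl, where the product is held as its BF2 chelate until aqueous hydrolysis, which shields the ketone from further reaction.

**Step 6**
Reactants: 10 1-(2-hydroxy-3,4,5,6-tetramethoxyphenyl)ethan-1-one; 11 3,4,5-trimethoxybenzaldehyde
Product: 13 (E)-1-(2-hydroxy-3,4,5,6-tetramethoxyphenyl)-3-(3,4,5-trimethoxyphenyl)prop-2-en-1-one, via racemic aldol adduct 12 (not isolated)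
Conditions: KOH (50% aq., 5 equiv), EtOH, rt, 36 h; then 2 M HCl to pH 3
Reagents that add atoms: none
Why: Claisen–Schmidt crossed aldol condensation in which only the methyl ketone can enolise and the aldehyde cannot self-condense, and E1cB dehydration of the racemic carbinol gives the conjugated, thermodynamically favoured E-alkene.

**Step 7**
Reactants: 13 (E)-1-(2-hydroxy-3,4,5,6-tetramethoxyphenyl)-3-(3,4,5-trimethoxyphenyl)prop-2-en-1-one
Product: 16 5,6,7,8-tetramethoxy-2-(3,4,5-trimethoxyphenyl)-4H-chromen-4-one, via flavanone 14 (not isolated), via 3-iodoflavanone 15 (not isolated)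
Conditions: I2 (10 mol %), DMSO, 130 °C, 3 h; aq. Na2S2O3 work-up
Reagents that add atoms: none
Why: iodine-catalysed oxidative cyclisation (oxa-Michael ring closure, α-iodination, loss of HI) with DMSO reoxidising HI to I2, and the transient C2/C3 stereocentres vanish when the pyranone double bond forms.

**Step 8**
Reactants: 16 5,6,7,8-tetramethoxy-2-(3,4,5-trimethoxyphenyl)-4H-chromen-4-one
Product: 18 Gardenin A (5-hydroxy-6,7,8-trimethoxy-2-(3,4,5-trimethoxyphenyl)-4H-chromen-4-one), via dichloroboron chelate 17 (not isolated)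
Conditions: BCl3 (1.5 equiv), CH2Cl2, −78 → 0 °C; then 1 M HCl, MeOH, rt
Reagents that add atoms: none
Why: chelation-controlled Lewis-acid ether cleavage, in which BCl3 bound to the C4 carbonyl cleaves only the peri 5-OMe through a six-membered O–B–O chelate, leaving the other six methyl ethers untouched at low temperature; hydrolysis then frees the hydrogen-bonded 5-OH.

**Compound list**
1 | 2,3,4-trimethoxybenzaldehyde | COc1ccc(C=O)c(OC)c1OC | starting material
2 | 2,3,4-trimethoxyphenyl formate | COc1ccc(OC=O)c(OC)c1OC | intermediate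
3 | 2,3,4-trimethoxyphenol | COc1ccc(O)c(OC)c1OC | intermediate
4 | 1,2,3,4-tetramethoxybenzene | COc1ccc(OC)c(OC)c1OC | intermediate
5 | N,N-dimethyl-(2,3,4,5-tetramethoxyphenyl)methaniminium chloride | C[N+](C)=Cc1cc(OC)c(OC)c(OC)c1OC.[Cl-] | intermediate
6 | 2,3,4,5-tetramethoxybenzaldehyde | COc1cc(C=O)c(OC)c(OC)c1OC | intermediate
7 | 2,3,4,5-tetramethoxyphenyl formate | COc1cc(OC=O)c(OC)c(OC)c1OC | intermediate
8 | 2,3,4,5-tetramethoxyphenol | COc1cc(O)c(OC)c(OC)c1OC | intermediate
9 | difluoroboron chelate of 10 (2,2-difluoro-4-methyl-5,6,7,8-tetramethoxy-1,3,2-benzodioxaborinine, O→B dative) | CC1=[O+][B-](F)(F)Oc2c1c(OC)c(OC)c(OC)c2OC | intermediate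
10 | 1-(2-hydroxy-3,4,5,6-tetramethoxyphenyl)ethan-1-one | CC(=O)c1c(O)c(OC)c(OC)c(OC)c1OC | intermediate
11 | 3,4,5-trimethoxybenzaldehyde | COc1cc(C=O)cc(OC)c1OC | starting material
12 | 3-hydroxy-1-(2-hydroxy-3,4,5,6-tetramethoxyphenyl)-3-(3,4,5-trimethoxyphenyl)propan-1-one (racemic) | COc1cc(C(O)CC(=O)c2c(O)c(OC)c(OC)c(OC)c2OC)cc(OC)c1OC | intermediate
13 | (E)-1-(2-hydroxy-3,4,5,6-tetramethoxyphenyl)-3-(3,4,5-trimethoxyphenyl)prop-2-en-1-one | COc1cc(/C=C/C(=O)c2c(O)c(OC)c(OC)c(OC)c2OC)cc(OC)c1OC | intermediate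
14 | 5,6,7,8-tetramethoxy-2-(3,4,5-trimethoxyphenyl)chroman-4-one (racemic) | COc1cc(C2CC(=O)c3c(OC)c(OC)c(OC)c(OC)c3O2)cc(OC)c1OC | intermediate
15 | 3-iodo-5,6,7,8-tetramethoxy-2-(3,4,5-trimethoxyphenyl)chroman-4-one (racemic, relative configuration not controlled) | COc1cc(C2Oc3c(OC)c(OC)c(OC)c(OC)c3C(=O)C2I)cc(OC)c1OC | intermediate
16 | 5,6,7,8-tetramethoxy-2-(3,4,5-trimethoxyphenyl)-4H-chromen-4-one | COc1cc(-c2cc(=O)c3c(OC)c(OC)c(OC)c(OC)c3o2)cc(OC)c1OC | intermediate
17 | dichloroboron chelate of Gardenin A (B bound to O5 and to the C4 carbonyl oxygen) | COc1cc(cc(OC)c1OC)C1=CC2=[O+][B-](Cl)(Cl)Oc3c(OC)c(OC)c(OC)c(O1)c23 | intermediate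
18 | Gardenin A, 5-hydroxy-6,7,8-trimethoxy-2-(3,4,5-trimethoxyphenyl)-4H-chromen-4-one (achiral) | COc1cc(-c2cc(=O)c3c(O)c(OC)c(OC)c(OC)c3o2)cc(OC)c1OC | target

**Totals**
Total step count: 8. Longest linear sequence: 8 steps (1 → 18); aldehyde 11 is used as bought.

**Three steps most likely to fail**

Step 5 (C-acetylation to a hexasubstituted benzene; risk of stalling at the O-acetate or of ether cleavage by BF3). The fallback sets out from 8 and comes back at 10, replacing electrophilic acylation by directed ortho-metalation. Phenol 8 is protected with MOMCl/i-Pr2NEt (CH2Cl2, 0 °C) to 1-(methoxymethoxy)-2,3,4,5-tetramethoxybenzene F1. n-BuLi (THF, 0 °C) removes the only ring hydrogen, which is flanked by OMOM and OMe, to give [2-(methoxymethoxy)-3,4,5,6-tetramethoxyphenyl]lithium F2. N-Methoxy-N-methylacetamide at −78 °C gives the lithium tetrahedral adduct F3, and aqueous NH4Cl releases 1-[2-(methoxymethoxy)-3,4,5,6-tetramethoxyphenyl]ethan-1-one F4. HCl in MeOH at 50 °C removes the MOM group and delivers 10.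

Step 6 (aldol condensation of a hindered, di-ortho-substituted, electron-rich ketone with a deactivated aldehyde; risk of low conversion or chalcone/flavanone mixtures). The fallback sets out from 10 and comes back at 16, replacing the aldol by an intermolecular Claisen-type C-acylation. LiHMDS (3.2 equiv, THF, −78 °C) turns 10 into the dilithium phenoxide–enolate F5. This is acylated on carbon by commercial 3,4,5-trimethoxybenzoyl chloride (COc1cc(C(Cl)=O)cc(OC)c1OC) to give, after acidic work-up, 1-(2-hydroxy-3,4,5,6-tetramethoxyphenyl)-3-(3,4,5-trimethoxyphenyl)propane-1,3-dione F6. Cyclodehydration with catalytic H2SO4 in AcOH at 95 °C closes ring C and gives flavone 16 directly, so chalcone 13 and step 7 are bypassed.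

Step 8 (mono-demethylation; risk of also cleaving the neighbouring 6-OMe). The fallback sets out from 16 and comes back at 18, replacing selective dealkylation by deliberate double cleavage followed by selective re-alkylation. AlBr3 in MeCN (0 °C → rt, then dilute HCl) removes both the 5- and 6-methyl groups to give 5,6-dihydroxy-7,8-dimethoxy-2-(3,4,5-trimethoxyphenyl)-4H-chromen-4-one F7. Me2SO4 (1.0 equiv) with K2CO3 in acetone then methylates only the free 6-OH, because the 5-OH is hydrogen-bonded to the carbonyl and unreactive, giving 18.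

**Further compounds**
F1 | step 5 | 1-(methoxymethoxy)-2,3,4,5-tetramethoxybenzene | COCOc1cc(OC)c(OC)c(OC)c1OC
F2 | step 5 | [2-(methoxymethoxy)-3,4,5,6-tetramethoxyphenyl]lithium | [Li]c1c(OCOC)c(OC)c(OC)c(OC)c1OC
F3 | step 5 | lithium 1-[methoxy(methyl)amino]-1-[2-(methoxymethoxy)-3,4,5,6-tetramethoxyphenyl]ethan-1-olate (tetrahedral adduct) | CON(C)C(C)(O[Li])c1c(OCOC)c(OC)c(OC)c(OC)c1OC
F4 | step 5 | 1-[2-(methoxymethoxy)-3,4,5,6-tetramethoxyphenyl]ethan-1-one | CC(=O)c1c(OCOC)c(OC)c(OC)c(OC)c1OC
F5 | step 6 | dilithium phenoxide–enolate of 10 | [Li]OC(=C)c1c(O[Li])c(OC)c(OC)c(OC)c1OC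
F6 | step 6 | 1-(2-hydroxy-3,4,5,6-tetramethoxyphenyl)-3-(3,4,5-trimethoxyphenyl)propane-1,3-dione | COc1cc(C(=O)CC(=O)c2c(O)c(OC)c(OC)c(OC)c2OC)cc(OC)c1OC
F7 | step 8 | 5,6-dihydroxy-7,8-dimethoxy-2-(3,4,5-trimethoxyphenyl)-4H-chromen-4-one | COc1cc(-c2cc(=O)c3c(O)c(O)c(OC)c(OC)c3o2)cc(OC)c1OC
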